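## Retrosynthetic overview

1. Target 18 is opened in a single flask operation back to the monocyclic dienone 16. The bonds cut are C3–CH and CMe2–CH (seven- and five-membered rings, oxidative radical bicyclisation) and C1–C8 (ring B, photochemical proton-transfer cyclisation).
2. 16 ⇒ 15 + prenyl bromide. 15 ⇒ bromoarene 6 + (S)-lavandulyl triflate 13 by alkylative dearomatisation. The bromine masks the carbon that later takes the prenyl group and leaves on work-up.
3. 6 ⇒ phloroglucinol, isobutyryl chloride, NBS and geranyl bromide. 13 ⇒ Evans deconjugative prenylation of a senecioyl imide.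
4. Ring order: ring A (bought as phloroglucinol) → ring B → seven-membered ring → cyclopentane. The last three rings all form in step 10.

**Numbering used:** C1 is the acyl-bearing bridgehead, C3 the carbon between the C2 and C4 carbonyls, C5 the geranyl-bearing bridgehead, C7 the CH, C8 the CMe2 and C9 the bridging C=O.

**Assumption:** Step 8 gives both C6 epimers, about 1:1. They are carried together and only the 6R series can build the cage. All SMILES show that series and one enol tautomer.

## Route

Step 1
Reactants: 1 phloroglucinol; 2 isobutyryl chloride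
Product: 3 phlorisobutyrophenone
Conditions: AlCl3 (3.5 equiv), PhNO2–CH2Cl2, 0 to 45 °C; aq HCl
Reagents that add atoms: none
Why: Friedel–Crafts C-acylation of the very electron-rich arene stops after one acyl group because the chelated aryl ketone deactivates the ring; no stereocentre is formed.

Step 2
Reactants: 3 phlorisobutyrophenone
Product: 4 3-bromophlorisobutyrophenone
Conditions: NBS (1.0 equiv), MeCN, −20 to 0 °C
Reagents that add atoms: N-bromosuccinimide O=C1CCC(=O)N1Br
Why: Electrophilic aromatic bromination takes one of the two equivalent free positions and leaves a single C–H carbon for step 3; no stereocentre is formed.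

Step 3
Reactants: 4 3-bromophlorisobutyrophenone; 5 geranyl bromide
Product: 6 3-bromo-5-geranylphlorisobutyrophenone
Conditions: K2CO3, acetone, rt to 40 °C
Reagents that add atoms: none
Why: Phenoxide C-alkylation (SN2 on the allylic bromide, E alkene kept) can rearomatise only at the one remaining C–H carbon, so the geranyl group is placed without ambiguity.

Step 4
Reactants: 7 (S)-4-benzyloxazolidin-2-one; 8 3,3-dimethylacryloyl chloride
Product: 9 (S)-4-benzyl-3-(3-methylbut-2-enoyl)oxazolidin-2-one
Conditions: n-BuLi, THF, −78 °C; then 8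
Reagents that add atoms: none
Why: N-acylation of the lithiated Evans auxiliary; the auxiliary centre is untouched.

Step 5
Reactants: 9 (S)-4-benzyl-3-(3-methylbut-2-enoyl)oxazolidin-2-one; 10 prenyl bromide
Product: 11 (S)-4-benzyl-3-[(2S)-5-methyl-2-(prop-1-en-2-yl)hex-4-enoyl]oxazolidin-2-one
Conditions: NaHMDS, THF, −78 °C; 10, −78 to −40 °C
Reagents that add atoms: none
Why: Evans deconjugative α-alkylation, in which γ-deprotonation gives the chelated Z(O)-dienolate and prenyl bromide attacks Cα on the face opposite the benzyl group, sets the later C7 centre.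

Step 6
Reactants: 11 (S)-4-benzyl-3-[(2S)-5-methyl-2-(prop-1-en-2-yl)hex-4-enoyl]oxazolidin-2-one
Product: 12 (S)-lavandulol
Conditions: LiBH4, H2O (1 equiv), Et2O, 0 °C
Reagents that add atoms: none
Why: Reductive cleavage of the imide gives the primary alcohol without enolisation, so the α-centre and the β,γ-alkene stay in place.

Step 7
Reactants: 12 (S)-lavandulol
Product: 13 (S)-lavandulyl triflate
Conditions: Tf2O, 2,6-lutidine, CH2Cl2, −78 °C; cold silica plug
Reagents that add atoms: triflic anhydride O=S(=O)(OS(=O)(=O)C(F)(F)F)C(F)(F)F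
Why: O-sulfonylation turns the β-branched primary alcohol into an electrophile reactive enough for C-alkylation; the stereocentre is not involved.

Step 8
Reactants: 6 3-bromo-5-geranylphlorisobutyrophenone; 13 (S)-lavandulyl triflate
Product: 15 (6R)-6-geranyl-3,5-dihydroxy-2-isobutyryl-6-[(2R)-5-methyl-2-(prop-1-en-2-yl)hex-4-enyl]cyclohexa-2,4-dien-1-one, via bromodienone 14 (not isolated)
Conditions: LiHMDS (3.1 equiv), THF, −78 to 0 °C; AcOH; aq NaHSO3, rt
Reagents that add atoms: none
Why: Alkylative dearomatisation of the lithium phenoxide goes to the geranyl-bearing carbon because the acyl- and bromo-bearing carbons are deactivated, the new quaternary centre (later C5) forms without facial bias, and bisulfite then reduces the positive bromine of the 2-bromo-1,3-dione unit to C–H.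

Step 9
Reactants: 15 (6R)-6-geranyl-3,5-dihydroxy-2-isobutyryl-6-[(2R)-5-methyl-2-(prop-1-en-2-yl)hex-4-enyl]cyclohexa-2,4-dien-1-one; 10 prenyl bromide
Product: 16 (6R)-6-geranyl-3,5-dihydroxy-2-isobutyryl-6-[(2R)-5-methyl-2-(prop-1-en-2-yl)hex-4-enyl]-4-prenylcyclohexa-2,4-dien-1-one
Conditions: NaOMe (1.0 equiv), MeOH, 0 °C; 10 (1.0 equiv)
Reagents that add atoms: none
Why: C-prenylation of the vinylogous acid at its only C–H carbon (hop β-acid type alkylation in a protic medium that favours C over O) places the prenyl group where the bromine stood; no new stereocentre is formed.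

Step 10
Reactants: 16 (6R)-6-geranyl-3,5-dihydroxy-2-isobutyryl-6-[(2R)-5-methyl-2-(prop-1-en-2-yl)hex-4-enyl]-4-prenylcyclohexa-2,4-dien-1-one
Product: 18 target CNP0280463.1, via bicyclic enol 17 (not isolated)
Conditions: 390 nm LED, degassed benzene (0.01 M), rt; evaporate; Mn(OAc)3·2H2O (2.5 equiv), Cu(OAc)2·H2O (0.2 equiv), AcOH, 50 °C
Reagents that add atoms: none
Why: Proposed new method: excitation of the chelated acyl-enol causes excited-state intramolecular proton transfer, the photoacid protonates the nearby and least hindered CH2 terminus of the isopropenyl group, and the tertiary C8 cation is captured by C1 of the same triketonate (closest known type: ESIPT photocyclisation of dearomatised acylphloroglucinols to type A cores), the tether fixing C1 and holding the C7 prenyl group endo in the 6R series only; Mn(OAc)3 then oxidises the C2–C4 enol of 17 to the C3 radical (closest known type: Mn(OAc)3/Cu(OAc)2 oxidative radical cyclisation of prenylated acylphloroglucinols), which can reach only the CH of the endo prenyl group (7-exo, with the CMe2 radical turned to the C6H2 side away from the C8 methyls), closes 5-exo onto the C3 prenyl group through a chair-like transition state that puts the new side chain trans to the CH2 bridge (Beckwith model), and loses hydrogen by organocopper elimination to the less substituted isopropenyl alkene.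

## Compound list

1 | phloroglucinol | Oc1cc(O)cc(O)c1 | starting material
2 | isobutyryl chloride | CC(C)C(=O)Cl | starting material
3 | phlorisobutyrophenone, 2-methyl-1-(2,4,6-trihydroxyphenyl)propan-1-one | CC(C)C(=O)c1c(O)cc(O)cc1O | intermediate
4 | 1-(3-bromo-2,4,6-trihydroxyphenyl)-2-methylpropan-1-one | CC(C)C(=O)c1c(O)cc(O)c(Br)c1O | intermediate
5 | geranyl bromide (E) | BrC/C=C(\C)CCC=C(C)C | starting material
6 | 1-{3-bromo-5-[(2E)-3,7-dimethylocta-2,6-dienyl]-2,4,6-trihydroxyphenyl}-2-methylpropan-1-one | CC(C)C(=O)c1c(O)c(Br)c(O)c(C/C=C(\C)CCC=C(C)C)c1O | intermediate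
7 | (S)-4-benzyloxazolidin-2-one | O=C1N[C@@H](Cc2ccccc2)CO1 | starting material
8 | 3,3-dimethylacryloyl chloride | CC(C)=CC(=O)Cl | starting material
9 | (S)-4-benzyl-3-(3-methylbut-2-enoyl)oxazolidin-2-one | CC(C)=CC(=O)N1[C@@H](Cc2ccccc2)COC1=O | intermediate
10 | prenyl bromide | CC(C)=CCBr | starting material
11 | (S)-4-benzyl-3-[(2S)-5-methyl-2-(prop-1-en-2-yl)hex-4-enoyl]oxazolidin-2-one | O=C([C@@H](CC=C(C)C)C(C)=C)N1[C@@H](Cc2ccccc2)COC1=O | intermediate
12 | (S)-lavandulol | OC[C@@H](CC=C(C)C)C(C)=C | intermediate
13 | (S)-lavandulyl triflate | O=S(=O)(OC[C@@H](CC=C(C)C)C(C)=C)C(F)(F)F | intermediate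
14 | 4-bromo derivative of 15 (6R, side chain 2R; formed with its 6S epimer; not isolated) | O=C1C(C(=O)C(C)C)=C(O)C(Br)=C(O)[C@@]1(C/C=C(\C)CCC=C(C)C)C[C@@H](CC=C(C)C)C(C)=C | intermediate
15 | (6R)-6-geranyl-3,5-dihydroxy-2-isobutyryl-6-[(2R)-5-methyl-2-(prop-1-en-2-yl)hex-4-enyl]cyclohexa-2,4-dien-1-one (with its 6S epimer) | O=C1C(C(=O)C(C)C)=C(O)C=C(O)[C@@]1(C/C=C(\C)CCC=C(C)C)C[C@@H](CC=C(C)C)C(C)=C | intermediate
16 | 4-prenyl derivative of 15 (6R, side chain 2R; with its 6S epimer) | O=C1C(C(=O)C(C)C)=C(O)C(CC=C(C)C)=C(O)[C@@]1(C/C=C(\C)CCC=C(C)C)C[C@@H](CC=C(C)C)C(C)=C | intermediate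
17 | (1S,5R,7R) type A bicyclo[3.3.1]nonane-2,4,9-trione in its enol form: C1 isobutyryl, C3 prenyl, C5 geranyl, C7 endo prenyl, C8 gem-dimethyl (not isolated) | O=C1[C@@]2(C/C=C(\C)CCC=C(C)C)C[C@@H](CC=C(C)C)C(C)(C)[C@](C(=O)C(C)C)(C2=O)C(O)=C1CC=C(C)C | intermediate
18 | CNP0280463.1, homoadamantane trione with fused cyclopentane: C1 S, C3 S, C5 R, C7 R, ring-fusion CH S, isopropenyl-bearing CH S | C=C(C)[C@@H]1C[C@@]23C(=O)[C@@]4(C/C=C(\C)CCC=C(C)C)C[C@@H](C[C@H]2C1(C)C)C(C)(C)[C@](C(=O)C(C)C)(C4=O)C3=O | target

## Step count and risks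

Total step count: 10. Longest linear sequence: 7 (steps 4 to 10).

**Step 10 (most likely to fail).**
- Risks:
  - The photoacid may protonate the proximal geranyl alkene instead of the isopropenyl group.
  - The cation may be caught by oxygen rather than by C1.
  - The boat-like closure that puts the C7 prenyl group endo may be slow.
- The fallback sets out from 16 and comes back at 18.
- NCS (CH2Cl2, 0 °C) chlorinates the most nucleophilic carbon to give the 4-chloro-4-prenyl trione F1. C1 is then the only carbon nucleophile left, and the oxidant for the later cascade is stored in the substrate.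
- Ring B is closed without light by cobalt hydride hydrogen-atom transfer with radical–polar crossover. The conditions are Co(salen), N-fluoro-2,4,6-collidinium triflate and (Me2SiH)2O in PhCF3–HFIP at 0 °C. This engages only the 1,1-disubstituted alkene and gives the 3-chloro bicycle F2.
- fac-Ir(ppy)3, K2HPO4 and blue LED in MeCN then cleave the C–Cl bond reductively to the same C3 radical. The 7-exo/5-exo cascade follows, and oxidation of the tertiary radical with proton loss gives 18.

**Step 8.**
- Risks: the β-branched triflate may alkylate oxygen, or react too slowly at a fully substituted carbon.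
- The fallback sets out from 4 and comes back at 15.
- The hard alkylation is done first, on the free C–H carbon of 4 with 13 (LiHMDS, THF). This gives the aromatic 3-bromo-5-lavandulylphlorisobutyrophenone F3.
- The quaternary centre is then made with the much more reactive geranyl bromide 5 (LiHMDS, THF, 0 °C), which gives 14.
- Aqueous NaHSO3 then gives 15.

**Step 3.**
- Risk: O-geranylation or dearomatising attack at the brominated carbon may lower the yield.
- The fallback sets out from 3 and comes back at 6.
- 3 is geranylated first (K2CO3, acetone) to 3-geranylphlorisobutyrophenone F4, which is separated from the bis-alkylated material.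
- The last free ring position is then brominated with NBS at −78 °C, where the arene reacts far faster than the alkenes.

## Further compounds

F1 | step 10 | (6S)-4-chloro-6-geranyl-2-isobutyryl-6-[(2R)-5-methyl-2-(prop-1-en-2-yl)hex-4-enyl]-4-prenylcyclohexane-1,3,5-trione, enol form, both C4 epimers | O=C1[C@@](C/C=C(\C)CCC=C(C)C)(C[C@@H](CC=C(C)C)C(C)=C)C(O)=C(C(=O)C(C)C)C(=O)C1(Cl)CC=C(C)C
F2 | step 10 | (1S,5S,7R)-3-chloro-5-geranyl-1-isobutyryl-8,8-dimethyl-3,7-diprenylbicyclo[3.3.1]nonane-2,4,9-trione, C7 prenyl endo, both C3 epimers | O=C1[C@@]2(C/C=C(\C)CCC=C(C)C)C[C@@H](CC=C(C)C)C(C)(C)[C@](C(=O)C(C)C)(C2=O)C(=O)C1(Cl)CC=C(C)C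
F3 | step 8 | 1-{3-bromo-2,4,6-trihydroxy-5-[(2R)-5-methyl-2-(prop-1-en-2-yl)hex-4-enyl]phenyl}-2-methylpropan-1-one | CC(C)C(=O)c1c(O)c(Br)c(O)c(C[C@@H](CC=C(C)C)C(C)=C)c1O
F4 | step 3 | 1-{3-[(2E)-3,7-dimethylocta-2,6-dienyl]-2,4,6-trihydroxyphenyl}-2-methylpropan-1-one | CC(C)C(=O)c1c(O)cc(O)c(C/C=C(\C)CCC=C(C)C)c1O
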